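**Plan**

- Retrosynthesis cuts, in this order: the two gallate ester C–O bonds; the interflavan bond C4(upper)–C6(lower); then, in the upper (epiafzelechin) unit, the ring C bonds C3–C4 and O1–C2. The lower unit is (−)-epicatechin.
- Enabling feature: C4 is the benzylic carbon on ring A, ortho/para to O5, O7 and O1, so it can carry either charge. C3 is the only oxygenated carbon of ring C and can serve as an acyl carbon. The O1–C2 ether holds C3 in a 1,6-relation to C4.
- Forward: a Mitsunobu ether makes O1–C2. C4 is then turned from its native electrophilic character into a carbanion (2-pyridyl sulfone, SmI2) and closes ring C onto the ester carbon C3, giving the flavan-3-one; two electrophilic carbons are joined by polarity reversal.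
- Hydride delivery anti to the C2 aryl sets 3R (2,3-cis). C4 is re-oxidised with DDQ, ring A is capped with two bromines, and the C4 cation is attacked by C6 of 8-bromo-epicatechin tetrabenzyl ether (C8 blocked), anti to O3, giving 4β→6.
- Double galloylation and one hydrogenolysis (13 benzyl groups, 3 bromines) finish the route. C2 comes from (S)-4-hydroxymandelic acid with Mitsunobu inversion, C3 from substrate-controlled reduction, C4 from anti addition, and the lower C2/C3 from (−)-epicatechin.

Key step: step 6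

Assumption: (S)-4-hydroxymandelic acid and 3,4,5-tris(benzyloxy)benzoyl chloride are taken as purchasable; flavan numbering is used for both units (ring A C4a–C8a, ring C O1–C4, ring B the 2-aryl group), and α/β refer to the usual flavan drawing in which the C2 aryl of a 2R unit is α.

**Route**

Step 1
Reactants: 1 2,4,6-trihydroxybenzaldehyde
Product: 2 2,4-bis(benzyloxy)-6-hydroxybenzaldehyde
Conditions: BnBr (2.1 equiv), K2CO3, DMF, 0 °C to rt
Reagents that add atoms: benzyl bromide, BrCc1ccccc1
Why: Williamson ether synthesis in which the 4-OH and one ortho OH are alkylated, while the remaining ortho OH, hydrogen-bonded to the formyl oxygen, should stay free at this stoichiometry.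

Step 2
Reactants: 3 (S)-4-hydroxymandelic acid
Product: 4 benzyl (2S)-2-[4-(benzyloxy)phenyl]-2-hydroxyacetate
Conditions: BnBr (2.2 equiv), K2CO3, DMF, rt
Reagents that add atoms: benzyl bromide, BrCc1ccccc1
Why: Carboxylate and phenoxide alkylation (Williamson type), since K2CO3 deprotonates only the acid and the phenol, so the secondary alcohol and the stereocentre are untouched.

Step 3
Reactants: 2 2,4-bis(benzyloxy)-6-hydroxybenzaldehyde; 4 benzyl (2S)-2-[4-(benzyloxy)phenyl]-2-hydroxyacetate
Product: 5 benzyl (2R)-2-[3,5-bis(benzyloxy)-2-formylphenoxy]-2-[4-(benzyloxy)phenyl]acetate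
Conditions: PPh3, DIAD, toluene/THF, 0 °C to rt
Reagents that add atoms: none
Why: Mitsunobu reaction in which the acidic phenol 2 displaces the activated secondary alcohol of 4 by SN2 with inversion (2S to 2R), the adjacent ester disfavouring ionisation and racemisation; this sets C2 of the upper unit.

Step 4
Reactants: 5 benzyl (2R)-2-[3,5-bis(benzyloxy)-2-formylphenoxy]-2-[4-(benzyloxy)phenyl]acetate
Product: 6 benzyl (2R)-2-[3,5-bis(benzyloxy)-2-(hydroxymethyl)phenoxy]-2-[4-(benzyloxy)phenyl]acetate
Conditions: NaBH4, CeCl3·7H2O, THF/MeOH, −40 °C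
Reagents that add atoms: none
Why: Luche-type chemoselective hydride reduction, the aryl aldehyde being reduced much faster than the benzyl ester at low temperature, in a nearly neutral medium that should not epimerise the acidic C2–H.

Step 5
Reactants: 6 benzyl (2R)-2-[3,5-bis(benzyloxy)-2-(hydroxymethyl)phenoxy]-2-[4-(benzyloxy)phenyl]acetate
Product: 7 benzyl (2R)-2-{3,5-bis(benzyloxy)-2-[(pyridin-2-ylsulfonyl)methyl]phenoxy}-2-[4-(benzyloxy)phenyl]acetate
Conditions: sodium pyridine-2-sulfinate (3 equiv), CF3CO2H (3 equiv), CH2Cl2, 0 °C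
Reagents that add atoms: sodium pyridine-2-sulfinate, [Na+].[O-]S(=O)c1ccccn1
Why: Acid-mediated SN1 substitution (dehydrative sulfonylation) in which the readily formed 2,4,6-trioxygenated benzyl cation is captured at sulfur by excess sulfinate, giving a bench-stable sulfone in place of a benzylic halide that could not be isolated.

Step 6
Reactants: 7 benzyl (2R)-2-{3,5-bis(benzyloxy)-2-[(pyridin-2-ylsulfonyl)methyl]phenoxy}-2-[4-(benzyloxy)phenyl]acetate
Product: 9 (2R)-5,7-bis(benzyloxy)-2-[4-(benzyloxy)phenyl]chroman-3-one, via benzylsamarium diiodide 8 (not isolated)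
Conditions: SmI2 (2.2 equiv), THF, −78 °C, slow addition of 7 at high dilution; then aq. NH4Cl
Reagents that add atoms: samarium diiodide, I[Sm]I
Why: Proposed new method: two single-electron transfers from SmI2 cleave the benzylic C–S bond (pyridine-2-sulfinate leaves) and give benzylsamarium 8, whose carbanionic C4 attacks the ester carbonyl C3 held in place by the O1–C2 ether link, and collapse of the samarium hemiketalate, at the latest on aqueous quench, expels benzyloxide to leave the ketone, so that the samarium and iodine atoms carried by 8 end up as trivalent samarium salts and not in 9. The closest known reactions are the SmI2-promoted intramolecular nucleophilic acyl substitution of halo esters to cyclic ketones and the SmI2 Barbier coupling of 2-pyridyl sulfones with carbonyl compounds; the sulfone stands in for a 2,4,6-trialkoxybenzyl halide, which would ionise and alkylate itself. Ring C (C4, C4a, C8a, O1, C2, C3) closes in the 6-exo-trig mode. No new stereocentre is formed, since C3 becomes a carbonyl, and C2 should be kept because the medium is aprotic and non-basic and the closure is intramolecular. The step needs reduction of the sulfone in preference to the α-aryloxy ester and to the product ketone, which the easily reduced heteroaryl sulfone, HMPA-free SmI2 at −78 °C, the use of only two equivalents and the persistence of the tetrahedral trivalent samarium alkoxide at low temperature should secure; high dilution suppresses Wurtz-type dimerisation.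

Step 7
Reactants: 9 (2R)-5,7-bis(benzyloxy)-2-[4-(benzyloxy)phenyl]chroman-3-one
Product: 10 (2R,3R)-5,7-bis(benzyloxy)-2-[4-(benzyloxy)phenyl]chroman-3-ol (5,7,4′-tri-O-benzyl-(−)-epiafzelechin)
Conditions: LiBH(s-Bu)3, LiBr, THF, −78 °C; then H2O
Reagents that add atoms: none
Why: Substrate-controlled ketone reduction in which the bulky tri-sec-butylborohydride attacks C3 from the face opposite the equatorial C2 aryl group, as established for benzylated flavan-3-ones, setting 3R with the 2,3-cis (epi) relationship.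

Step 8
Reactants: 10 5,7,4′-tri-O-benzyl-(−)-epiafzelechin
Product: 11 (2R,3R,4S)-5,7-bis(benzyloxy)-2-[4-(benzyloxy)phenyl]-4-(2-ethoxyethoxy)chroman-3-ol (the 4β ether)
Conditions: DDQ (2 equiv), 2-ethoxyethanol, CH2Cl2, rt
Reagents that add atoms: 2-ethoxyethanol, CCOCCO
Why: Oxidative benzylic C–H functionalisation in which DDQ abstracts hydride from C4 (stabilised through ring A by O5, O7 and O1) and the alcohol adds anti to the C2 aryl and C3 hydroxyl groups to give the 4β ether, a known activation of benzylated flavan-3-ols whose C4 centre is ionised again in step 12.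

Step 9
Reactants: 11 the 4β-(2-ethoxyethoxy) ether
Product: 12 (2R,3R,4S)-5,7-bis(benzyloxy)-2-[4-(benzyloxy)phenyl]-6,8-dibromo-4-(2-ethoxyethoxy)chroman-3-ol
Conditions: NBS (2.1 equiv), CH2Cl2, −20 °C to rt, dark
Reagents that add atoms: N-bromosuccinimide, O=C1CCC(=O)N1Br
Why: Electrophilic aromatic bromination of the two free ring A positions (each ortho/para to three oxygens, far more reactive than ring B or the benzyl groups), which caps ring A so that the later C4 cation cannot attack another molecule of its own kind.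

Step 10
Reactants: 13 (−)-epicatechin
Product: 14 5,7,3′,4′-tetra-O-benzyl-(−)-epicatechin
Conditions: BnBr (4.4 equiv), K2CO3, DMF, 0 °C to rt
Reagents that add atoms: benzyl bromide, BrCc1ccccc1
Why: Williamson ether synthesis of the four phenols under carbonate conditions that leave the secondary C3 alcohol and both stereocentres untouched (a known transformation).

Step 11
Reactants: 14 5,7,3′,4′-tetra-O-benzyl-(−)-epicatechin
Product: 15 5,7,3′,4′-tetra-O-benzyl-8-bromo-(−)-epicatechin
Conditions: NBS (1.0 equiv), CH2Cl2, −78 °C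
Reagents that add atoms: N-bromosuccinimide, O=C1CCC(=O)N1Br
Why: Electrophilic aromatic bromination in which one equivalent of NBS at low temperature goes to C8, the known preferred site of benzylated flavan-3-ols, leaving C6 as the only nucleophilic ring A position.

Step 12
Reactants: 12 the 6,8-dibromo 4β-(2-ethoxyethoxy) ether; 15 5,7,3′,4′-tetra-O-benzyl-8-bromo-(−)-epicatechin
Product: 16 5,7,4′-tri-O-benzyl-6,8-dibromo-(−)-epiafzelechin-(4β→6)-5,7,3′,4′-tetra-O-benzyl-8-bromo-(−)-epicatechin
Conditions: TMSOTf (0.2 equiv), 15 (3 equiv), CH2Cl2, −78 to −30 °C; then Et3N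
Reagents that add atoms: none
Why: Lewis-acid-mediated Friedel–Crafts alkylation in which ionisation of the C4 ether of 12 gives the ring-A-stabilised cation, and C6, the only free ring A carbon of 15, attacks from the β face, anti to the axial C3 hydroxyl and the C2 aryl group, setting the 4β (3,4-trans) configuration and the 4→6 linkage by the known halo-capping principle.

Step 13
Reactants: 16 the tribromo heptabenzyl dimer diol
Product: 17 3-O-[3,4,5-tris(benzyloxy)benzoyl]-5,7,4′-tri-O-benzyl-6,8-dibromo-(−)-epiafzelechin-(4β→6)-3-O-[3,4,5-tris(benzyloxy)benzoyl]-5,7,3′,4′-tetra-O-benzyl-8-bromo-(−)-epicatechin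
Conditions: 3,4,5-tris(benzyloxy)benzoyl chloride (5 equiv), DMAP (cat.), pyridine, 40 °C
Reagents that add atoms: 3,4,5-tris(benzyloxy)benzoyl chloride, O=C(Cl)c1cc(OCc2ccccc2)c(OCc2ccccc2)c(OCc2ccccc2)c1
Why: DMAP-catalysed acylation (nucleophilic acyl transfer) of both secondary alcohols with excess acid chloride, as known for benzylated 4→8 dimers, with no stereocentre touched.

Step 14
Reactants: 17 the fully protected bis-gallate
Product: 18 (−)-epiafzelechin 3-O-gallate-(4β→6)-(−)-epicatechin 3-O-gallate (CNP0169607.1)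
Conditions: H2 (1 atm), Pd(OH)2/C, Et3N, THF/MeOH/H2O, rt
Reagents that add atoms: none
Why: Heterogeneous catalytic hydrogenolysis should cleave all thirteen benzyl ethers and the three aryl C–Br bonds while the gallate esters, the interflavan bond and all five stereocentres survive, triethylamine buffering the HBr that would otherwise cleave the acid-labile C4–C6 bond.

**Compound list**

1 | 2,4,6-trihydroxybenzaldehyde | O=Cc1c(O)cc(O)cc1O | starting material
2 | 2,4-bis(benzyloxy)-6-hydroxybenzaldehyde | O=Cc1c(O)cc(OCc2ccccc2)cc1OCc1ccccc1 | intermediate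
3 | (S)-4-hydroxymandelic acid, (2S)-2-hydroxy-2-(4-hydroxyphenyl)acetic acid | O[C@H](C(=O)O)c1ccc(O)cc1 | starting material
4 | benzyl (2S)-2-[4-(benzyloxy)phenyl]-2-hydroxyacetate | O[C@H](C(=O)OCc1ccccc1)c1ccc(OCc2ccccc2)cc1 | intermediate
5 | benzyl (2R)-2-[3,5-bis(benzyloxy)-2-formylphenoxy]-2-[4-(benzyloxy)phenyl]acetate | O=Cc1c(O[C@@H](C(=O)OCc2ccccc2)c2ccc(OCc3ccccc3)cc2)cc(OCc2ccccc2)cc1OCc1ccccc1 | intermediate
6 | benzyl (2R)-2-[3,5-bis(benzyloxy)-2-(hydroxymethyl)phenoxy]-2-[4-(benzyloxy)phenyl]acetate | OCc1c(O[C@@H](C(=O)OCc2ccccc2)c2ccc(OCc3ccccc3)cc2)cc(OCc2ccccc2)cc1OCc1ccccc1 | intermediate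
7 | benzyl (2R)-2-{3,5-bis(benzyloxy)-2-[(pyridin-2-ylsulfonyl)methyl]phenoxy}-2-[4-(benzyloxy)phenyl]acetate | O=S(=O)(Cc1c(O[C@@H](C(=O)OCc2ccccc2)c2ccc(OCc3ccccc3)cc2)cc(OCc2ccccc2)cc1OCc1ccccc1)c1ccccn1 | intermediate
8 | benzylsamarium diiodide formed from 7 (SmI2 group on the benzylic carbon in place of the pyridylsulfonyl group; 2R) | I[Sm](I)Cc1c(O[C@@H](C(=O)OCc2ccccc2)c2ccc(OCc3ccccc3)cc2)cc(OCc2ccccc2)cc1OCc1ccccc1 | intermediate
9 | (2R)-5,7-bis(benzyloxy)-2-[4-(benzyloxy)phenyl]chroman-3-one | O=C1Cc2c(OCc3ccccc3)cc(OCc3ccccc3)cc2O[C@@H]1c1ccc(OCc2ccccc2)cc1 | intermediate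
10 | (2R,3R)-5,7-bis(benzyloxy)-2-[4-(benzyloxy)phenyl]chroman-3-ol (5,7,4′-tri-O-benzyl-(−)-epiafzelechin) | O[C@@H]1Cc2c(OCc3ccccc3)cc(OCc3ccccc3)cc2O[C@@H]1c1ccc(OCc2ccccc2)cc1 | intermediate
11 | (2R,3R,4S)-5,7-bis(benzyloxy)-2-[4-(benzyloxy)phenyl]-4-(2-ethoxyethoxy)chroman-3-ol (4β ether, 2,3-cis-3,4-trans) | O[C@@H]1[C@@H](OCCOCC)c2c(OCc3ccccc3)cc(OCc3ccccc3)cc2O[C@@H]1c1ccc(OCc2ccccc2)cc1 | intermediate
12 | (2R,3R,4S)-5,7-bis(benzyloxy)-2-[4-(benzyloxy)phenyl]-6,8-dibromo-4-(2-ethoxyethoxy)chroman-3-ol | O[C@@H]1[C@@H](OCCOCC)c2c(OCc3ccccc3)c(Br)c(OCc3ccccc3)c(Br)c2O[C@@H]1c1ccc(OCc2ccccc2)cc1 | intermediate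
13 | (−)-epicatechin, (2R,3R) | O[C@@H]1Cc2c(O)cc(O)cc2O[C@@H]1c1ccc(O)c(O)c1 | starting material
14 | 5,7,3′,4′-tetra-O-benzyl-(−)-epicatechin | O[C@@H]1Cc2c(OCc3ccccc3)cc(OCc3ccccc3)cc2O[C@@H]1c1ccc(OCc2ccccc2)c(OCc2ccccc2)c1 | intermediate
15 | 5,7,3′,4′-tetra-O-benzyl-8-bromo-(−)-epicatechin | O[C@@H]1Cc2c(OCc3ccccc3)cc(OCc3ccccc3)c(Br)c2O[C@@H]1c1ccc(OCc2ccccc2)c(OCc2ccccc2)c1 | intermediate
16 | 5,7,4′-tri-O-benzyl-6,8-dibromo-(−)-epiafzelechin-(4β→6)-5,7,3′,4′-tetra-O-benzyl-8-bromo-(−)-epicatechin (both C3 hydroxyls free) | O[C@@H]1[C@@H](c2c(OCc4ccccc4)c(Br)c3c(c2OCc2ccccc2)C[C@@H](O)[C@@H](c2ccc(OCc4ccccc4)c(OCc4ccccc4)c2)O3)c2c(OCc3ccccc3)c(Br)c(OCc3ccccc3)c(Br)c2O[C@@H]1c1ccc(OCc2ccccc2)cc1 | intermediate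
17 | 16 with both C3 hydroxyls esterified as 3,4,5-tris(benzyloxy)benzoates | O=C(O[C@@H]1[C@@H](c2c(OCc4ccccc4)c(Br)c3c(c2OCc2ccccc2)C[C@@H](OC(=O)c2cc(OCc4ccccc4)c(OCc4ccccc4)c(OCc4ccccc4)c2)[C@@H](c2ccc(OCc4ccccc4)c(OCc4ccccc4)c2)O3)c2c(OCc3ccccc3)c(Br)c(OCc3ccccc3)c(Br)c2O[C@@H]1c1ccc(OCc2ccccc2)cc1)c1cc(OCc2ccccc2)c(OCc2ccccc2)c(OCc2ccccc2)c1 | intermediate
18 | (−)-epiafzelechin 3-O-gallate-(4β→6)-(−)-epicatechin 3-O-gallate; upper unit 2R,3R,4S, lower unit 2R,3R | O=C(O[C@@H]1[C@@H](c2c(O)cc3c(c2O)C[C@@H](OC(=O)c2cc(O)c(O)c(O)c2)[C@@H](c2ccc(O)c(O)c2)O3)c2c(O)cc(O)cc2O[C@@H]1c1ccc(O)cc1)c1cc(O)c(O)c(O)c1 | target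

**Step count and risks**

Total step count: 14. Longest linear sequence: 11 steps (steps 1, 3–9, 12–14).

Steps most likely to fail:

1. Step 6 (Proposed new method). The benzylsamarium may be protonated before it cyclises, by internal transfer of the acidic C2–H or by the sulfone CH2 of unreacted 7. The benzylic radical may dimerise before the second electron transfer. The freed ketone may be reduced further with loss of the aryloxy bond at C2. The fallback uses known chemistry and needs no carbanion at C4: a titanium-mediated carbonyl–ester coupling (McMurry-type oxo ester cyclisation). It sets out from formyl ester 5. Slow addition of 5 to low-valent titanium (TiCl3, Zn–Cu couple, DME, reflux, high dilution) should join the formyl carbon C4 to the ester carbon C3 and give the cyclic enol ether (2R)-3,5,7-tris(benzyloxy)-2-[4-(benzyloxy)phenyl]-2H-chromene F1. Mild aqueous acid (oxalic acid, wet THF) should hydrolyse the enol benzyl ether to ketone 9, where the route is rejoined; steps 4 and 5 are then not needed.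

2. Step 12. Attack by the hindered, bromine-deactivated C6 (flanked by two benzyloxy groups) may be slow, so that the C4 cation is lost by elimination or hydrolysis, and facial selectivity may erode at the higher temperature then needed. The fallback replaces oxophilic by thiophilic activation and sets out from 12. The C4 ether is exchanged for a thioether (phenylmethanethiol, BF3·OEt2 cat., CH2Cl2, −40 °C) to give 5,7,4′-tri-O-benzyl-4β-(benzylsulfanyl)-6,8-dibromo-(−)-epiafzelechin F2. AgBF4 in THF at 0 °C, under neutral conditions that tolerate long reaction times, should then release the cation in the presence of 15 and give 16, where the route is rejoined.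

3. Step 13. Acylation of the axial C3 hydroxyl of the upper unit, flanked by the C2 and C4 aryl groups, may stay incomplete so that the mono-ester accumulates, or the material may decompose when the reaction is forced. The fallback forms both esters before the interflavan bond and sets out from 12 and 15. Each is acylated on its own with 3,4,5-tris(benzyloxy)benzoyl chloride (DMAP, pyridine), giving 5,7,4′-tri-O-benzyl-6,8-dibromo-4β-(2-ethoxyethoxy)-3-O-[3,4,5-tris(benzyloxy)benzoyl]-(−)-epiafzelechin F3 and 5,7,3′,4′-tetra-O-benzyl-8-bromo-3-O-[3,4,5-tris(benzyloxy)benzoyl]-(−)-epicatechin F4. Union of F3 and F4 with TMSOTf in CH2Cl2 at low temperature, where the C3 ester shields the α face by neighbouring-group participation, should give 17 directly, where the route is rejoined.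

Further compounds
F1 | step 6 | (2R)-3,5,7-tris(benzyloxy)-2-[4-(benzyloxy)phenyl]-2H-chromene | O(Cc1ccccc1)C1=Cc2c(OCc3ccccc3)cc(OCc3ccccc3)cc2O[C@@H]1c1ccc(OCc2ccccc2)cc1
F2 | step 12 | 5,7,4′-tri-O-benzyl-4β-(benzylsulfanyl)-6,8-dibromo-(−)-epiafzelechin | O[C@@H]1[C@@H](SCc3ccccc3)c2c(OCc3ccccc3)c(Br)c(OCc3ccccc3)c(Br)c2O[C@@H]1c1ccc(OCc2ccccc2)cc1
F3 | step 13 | 5,7,4′-tri-O-benzyl-6,8-dibromo-4β-(2-ethoxyethoxy)-3-O-[3,4,5-tris(benzyloxy)benzoyl]-(−)-epiafzelechin | O=C(O[C@@H]1[C@@H](OCCOCC)c2c(OCc3ccccc3)c(Br)c(OCc3ccccc3)c(Br)c2O[C@@H]1c1ccc(OCc2ccccc2)cc1)c1cc(OCc2ccccc2)c(OCc2ccccc2)c(OCc2ccccc2)c1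
F4 | step 13 | 5,7,3′,4′-tetra-O-benzyl-8-bromo-3-O-[3,4,5-tris(benzyloxy)benzoyl]-(−)-epicatechin | O=C(O[C@@H]1Cc2c(OCc3ccccc3)cc(OCc3ccccc3)c(Br)c2O[C@@H]1c1ccc(OCc2ccccc2)c(OCc2ccccc2)c1)c1cc(OCc2ccccc2)c(OCc2ccccc2)c(OCc2ccccc2)c1
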